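**Retrosynthetic overview**
- The target is (2R,3R)-7-O-geranylfustin. The last operations, read backwards: fluoride removal of the two catechol TBS ethers, C3–OH by oxygen transfer to a C3=C4 enol silane anti to the C2 aryl, C2–H by asymmetric CuH conjugate reduction of a flavone, and the 7-O-geranyl group by Williamson etherification.
- The plan rests on C4. This carbonyl carbon of ring C is bonded only to C4a of ring A and to C3 of the C3–C2–ring B chain, so it is excised as carbon monoxide.
- That cut leaves 4-iodoresorcinol (ring A with O1 and the 7-OH) and 3,4-bis-TBS-oxyphenylacetylene (C3, C2, ring B). One palladium operation forms C4a–C4, C4–C3 and O1–C2.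
- Rings A and B are bought. Ring C is the only ring made, first as the flat pyranone and later made stereogenic at C2 and then C3. The geranyl group goes on after the palladium step, so no allylic aryl ether meets zerovalent palladium.
- The alkyne comes from 3,4-dihydroxybenzaldehyde by silylation and Corey–Fuchs homologation.

Key step: step 4

Assumption: the facial sense of (S)-DTBM-SEGPHOS-ligated CuH on a flavone is assigned by analogy with other β,β-disubstituted cyclic enones. If the first run shows the 2R enol silane, the equally available (R)-ligand is used and nothing else changes.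

**Step 1**
Reactants: 1 3,4-dihydroxybenzaldehyde
Product: 2 3,4-bis(tert-butyldimethylsilyloxy)benzaldehyde
Conditions: TBSCl (2.4 equiv), imidazole (5 equiv), DMF, 0 °C to rt
Reagents that add atoms: tert-butyldimethylsilyl chloride, CC(C)(C)[Si](C)(C)Cl
Why: Imidazole-promoted silylation of phenols is standard, and silyl ethers are the catechol protection that can be removed at the end without strong acid, base or hydrogen, which the geranyl ether and the dihydroflavonol would not tolerate.

**Step 2**
Reactants: 2 3,4-bis(tert-butyldimethylsilyloxy)benzaldehyde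
Product: 3 4-(2,2-dibromoethenyl)-1,2-bis(tert-butyldimethylsilyloxy)benzene
Conditions: CBr4 (2 equiv), PPh3 (4 equiv), CH2Cl2, 0 °C
Reagents that add atoms: carbon tetrabromide, BrC(Br)(Br)Br
Why: First stage of the Corey–Fuchs homologation (Ramirez dibromo-olefination), in which Ph3P=CBr2 made from CBr4 and PPh3 undergoes a Wittig reaction with the aldehyde under base-free conditions that spare aryl silyl ethers, unlike the K2CO3/MeOH of the Ohira–Bestmann variant.

**Step 3**
Reactants: 3 4-(2,2-dibromoethenyl)-1,2-bis(tert-butyldimethylsilyloxy)benzene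
Product: 5 4-ethynyl-1,2-bis(tert-butyldimethylsilyloxy)benzene, via lithium acetylide 4 (not isolated)
Conditions: n-BuLi (2.1 equiv), THF, −78 to −20 °C; then sat. aq NH4Cl
Reagents that add atoms: none
Why: Second stage of the Corey–Fuchs homologation, in which bromine–lithium exchange, loss of LiBr and a Fritsch–Buttenberg–Wiechell 1,2-shift give the alkyne, the second equivalent of n-BuLi holds it as acetylide 4 until the buffered quench, and aryl TBS ethers are inert to n-BuLi at this temperature.

**Step 4**
Reactants: 5 4-ethynyl-1,2-bis(tert-butyldimethylsilyloxy)benzene; 6 4-iodoresorcinol; 7 carbon monoxide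
Product: 10 7-hydroxy-3',4'-bis(tert-butyldimethylsilyloxy)flavone, via ynone 8 (not isolated), via enaminone 9 (not isolated)
Conditions: PdCl2(dppf) (3 mol %), CO (5 bar), Et2NH (10 equiv), 1,4-dioxane, 70 °C, no copper salt
Reagents that add atoms: none
Why: Zerovalent palladium formed in situ from PdCl2(dppf) inserts into the C–I bond of 6, CO inserts, and the acyl-palladium takes up the amine-deprotonated alkyne 5 and reductively eliminates to ynone 8, which forms C4a–C4 and C4–C3. This is the known carbonylative Sonogashira coupling of ortho-iodophenols with terminal alkynes, followed by in situ cyclisation to flavones. Conjugate addition of Et2NH to 8 is reversible and holds the material as enaminone 9; attack of the ortho phenol on C2 of 9 and expulsion of the amine then form O1–C2, closing ring C in a net 6-endo-dig sense. No stereocentre is formed. The step needs carbonylation ahead of alkynylation (otherwise a 2-arylbenzofuran), 6-endo rather than 5-exo closure (otherwise an aurone) and use of the correct hydroxyl: omitting copper and keeping CO under pressure secure the first, the amino group of 9 marks C2 as the only electrophilic carbon and secures the second, and geometry secures the third because only the hydroxyl ortho to iodine can reach C2. The hydroxyl para to iodine takes no part and emerges as the one unprotected phenol of 10, at C7, ready for geranylation.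

**Step 5**
Reactants: 10 7-hydroxy-3',4'-bis(tert-butyldimethylsilyloxy)flavone; 11 geranyl bromide
Product: 12 7-geranyloxy-3',4'-bis(tert-butyldimethylsilyloxy)flavone
Conditions: K2CO3 (1.2 equiv), dry acetone, rt to 40 °C
Reagents that add atoms: none
Why: Williamson etherification, in which the 7-OH is a vinylogous carboxylic acid and the only acidic site of 10 so a weak base suffices, the primary allylic bromide reacts by direct SN2 displacement that keeps the E-alkene, and the well stabilised 7-phenoxide is too poor a nucleophile to strip silicon from the catechol.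

**Step 6**
Reactants: 12 7-geranyloxy-3',4'-bis(tert-butyldimethylsilyloxy)flavone
Product: 13 (2S)-2-[3,4-bis(tert-butyldimethylsilyloxy)phenyl]-4-(diphenylsilyloxy)-7-geranyloxy-2H-chromene
Conditions: Cu(OAc)2 (5 mol %), (S)-DTBM-SEGPHOS (5.5 mol %), Ph2SiH2 (1.5 equiv), toluene, 0 °C to rt, no protic additive; filtered through dry Florisil under Ar, concentrated, used crude
Reagents that add atoms: diphenylsilane, [SiH2](c1ccccc1)c1ccccc1
Why: Copper hydride catalysed asymmetric conjugate reduction (1,4-hydrosilylation), known for β,β-disubstituted cyclic enones and 2-substituted chromones, in which the ligand pocket directs hydride to one face of C2 and so sets C2 (S here, R in the target once the 3-OH changes the priorities), σ-bond metathesis of the copper enolate with Si–H gives enol silane 13, the absence of a proton source keeps C4 masked against 1,2-reduction and avoids a free enolate that could open ring C, and the unactivated geranyl alkenes are not hydrocuprated.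

**Step 7**
Reactants: 13 (2S)-2-[3,4-bis(tert-butyldimethylsilyloxy)phenyl]-4-(diphenylsilyloxy)-7-geranyloxy-2H-chromene
Product: 16 (2R,3R)-7-geranyloxy-3-hydroxy-3',4'-bis(tert-butyldimethylsilyloxy)flavanone, via siloxy epoxide 14 (not isolated), via 3-silyloxy ketone 15 (not isolated)
Conditions: 2-(phenylsulfonyl)-3-phenyloxaziridine (1.5 equiv), CH2Cl2, rt to 35 °C; then 10% aq citric acid, THF, 0 °C
Reagents that add atoms: 2-(phenylsulfonyl)-3-phenyloxaziridine, O=S(=O)(c1ccccc1)N1OC1c1ccccc1
Why: Rubottom-type oxidation with a Davis N-sulfonyloxaziridine, a known neutral aprotic oxidation of silyl enol ethers, in which oxygen goes to the electron-rich C3=C4 bond on the face opposite the C2 aryl group (substrate control, setting C3 trans to C2), epoxide 14 opens with a 1,4-silyl shift to 15 whose labile silyl ether is hydrolysed in the mild acid work-up, and the reagent is too weak an epoxidising agent to attack the two trisubstituted geranyl alkenes at this temperature.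

**Step 8**
Reactants: 16 (2R,3R)-7-geranyloxy-3-hydroxy-3',4'-bis(tert-butyldimethylsilyloxy)flavanone
Product: 17 (2R,3R)-7-geranyloxy-3,3',4'-trihydroxyflavanone (CNP0508026.1)
Conditions: Et3N·3HF (6 equiv), THF, 0 °C to rt, Ar; pH 6 buffer work-up
Reagents that add atoms: none
Why: Fluoride cleavage of aryl silyl ethers with weakly acidic Et3N·3HF avoids the phenoxide and enolate conditions under which dihydroflavonols open ring C and epimerise at C2 and C3, and it leaves the allylic aryl ether and both alkenes untouched.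

**Compound list**
1 | 3,4-dihydroxybenzaldehyde | O=Cc1ccc(O)c(O)c1 | starting material
2 | 3,4-bis(tert-butyldimethylsilyloxy)benzaldehyde | O=Cc1ccc(O[Si](C)(C)C(C)(C)C)c(O[Si](C)(C)C(C)(C)C)c1 | intermediate
3 | 4-(2,2-dibromoethenyl)-1,2-bis(tert-butyldimethylsilyloxy)benzene | BrC(Br)=Cc1ccc(O[Si](C)(C)C(C)(C)C)c(O[Si](C)(C)C(C)(C)C)c1 | intermediate
4 | lithium [3,4-bis(tert-butyldimethylsilyloxy)phenyl]acetylide (formed in the flask) | [Li]C#Cc1ccc(O[Si](C)(C)C(C)(C)C)c(O[Si](C)(C)C(C)(C)C)c1 | intermediate
5 | 4-ethynyl-1,2-bis(tert-butyldimethylsilyloxy)benzene | C#Cc1ccc(O[Si](C)(C)C(C)(C)C)c(O[Si](C)(C)C(C)(C)C)c1 | intermediate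
6 | 4-iodoresorcinol (4-iodobenzene-1,3-diol) | Oc1ccc(I)c(O)c1 | starting material
7 | carbon monoxide | [C-]#[O+] | starting material
8 | 1-(2,4-dihydroxyphenyl)-3-[3,4-bis(tert-butyldimethylsilyloxy)phenyl]prop-2-yn-1-one (formed in the flask) | O=C(C#Cc1ccc(O[Si](C)(C)C(C)(C)C)c(O[Si](C)(C)C(C)(C)C)c1)c1ccc(O)cc1O | intermediate
9 | (E)-3-(diethylamino)-1-(2,4-dihydroxyphenyl)-3-[3,4-bis(tert-butyldimethylsilyloxy)phenyl]prop-2-en-1-one (formed in the flask) | O=C(/C=C(/N(CC)CC)c1ccc(O[Si](C)(C)C(C)(C)C)c(O[Si](C)(C)C(C)(C)C)c1)c1ccc(O)cc1O | intermediate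
10 | 7-hydroxy-3',4'-bis(tert-butyldimethylsilyloxy)flavone | Oc1ccc2c(c1)oc(-c1ccc(O[Si](C)(C)C(C)(C)C)c(O[Si](C)(C)C(C)(C)C)c1)cc2=O | intermediate
11 | geranyl bromide, (2E)-1-bromo-3,7-dimethylocta-2,6-diene | CC(C)=CCC/C(C)=C/CBr | starting material
12 | 7-geranyloxy-3',4'-bis(tert-butyldimethylsilyloxy)flavone | CC(C)=CCC/C(C)=C/COc1ccc2c(c1)oc(-c1ccc(O[Si](C)(C)C(C)(C)C)c(O[Si](C)(C)C(C)(C)C)c1)cc2=O | intermediate
13 | (2S)-2-[3,4-bis(tert-butyldimethylsilyloxy)phenyl]-4-(diphenylsilyloxy)-7-geranyloxy-2H-chromene | CC(C)=CCC/C(C)=C/COc1ccc2c(c1)O[C@H](c1ccc(O[Si](C)(C)C(C)(C)C)c(O[Si](C)(C)C(C)(C)C)c1)C=C2O[SiH](c1ccccc1)c1ccccc1 | intermediate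
14 | 3,4-epoxide of 13, oxirane oxygen on the face opposite the C2 aryl group, (2R,3R,4R) in flavan numbering (formed in the flask) | CC(C)=CCC/C(C)=C/COc1ccc2c(c1)O[C@H](c1ccc(O[Si](C)(C)C(C)(C)C)c(O[Si](C)(C)C(C)(C)C)c1)[C@H]3O[C@@]23O[SiH](c1ccccc1)c1ccccc1 | intermediate
15 | (2R,3R)-3-(diphenylsilyloxy)-7-geranyloxy-3',4'-bis(tert-butyldimethylsilyloxy)flavanone (formed in the flask) | CC(C)=CCC/C(C)=C/COc1ccc2c(c1)O[C@H](c1ccc(O[Si](C)(C)C(C)(C)C)c(O[Si](C)(C)C(C)(C)C)c1)[C@@H](O[SiH](c1ccccc1)c1ccccc1)C2=O | intermediate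
16 | (2R,3R)-7-geranyloxy-3-hydroxy-3',4'-bis(tert-butyldimethylsilyloxy)flavanone (2,3-trans) | CC(C)=CCC/C(C)=C/COc1ccc2c(c1)O[C@H](c1ccc(O[Si](C)(C)C(C)(C)C)c(O[Si](C)(C)C(C)(C)C)c1)[C@@H](O)C2=O | intermediate
17 | (2R,3R)-7-geranyloxy-3,3',4'-trihydroxyflavanone (7-O-geranylfustin, CNP0508026.1) | CC(C)=CCC/C(C)=C/COc1ccc2c(c1)O[C@H](c1ccc(O)c(O)c1)[C@@H](O)C2=O | target

**Totals**
Total step count: 8.
Longest linear sequence: 8 steps (1 to 17). Compounds 6, 7 and 11 are bought and enter directly.

**Steps most likely to fail**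

*Step 6.*
- What may go wrong:
  - A 2-aryl pyranone is the least electrophilic member of its class, so hydrocupration may be slow.
  - The copper enolate may expel the ring A phenoxide by β-elimination before silicon traps it, which opens ring C and erases C2.
  - Facial discrimination by the ligand may be insufficient.
- Fallback (from 10 back to 16): C2 is set with hydrogen before the geranyl alkenes are present.
  - Benzylation of 10 (BnBr, K2CO3, acetone) gives 7-benzyloxy-3',4'-bis(tert-butyldimethylsilyloxy)flavone F1.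
  - Ruthenium–NHC asymmetric hydrogenation is established for flavones. The conditions are [Ru(cod)(2-methylallyl)2], SINpEt·HBF4 of the appropriate hand, KOt-Bu, H2 at 100 bar and toluene/hexane. It should give the (2S,4S)-cis-flavan-4-ol F2.
  - Dess–Martin periodinane returns the ketone as the (2S)-7-benzyloxyflavanone F3.
  - Hydrogenolysis (H2, Pd/C, EtOAc) frees the phenol as the (2S)-7-hydroxyflavanone F4.
  - A Mitsunobu etherification with geraniol (PPh3, DIAD, THF, 0 °C), which is neutral and should not racemise C2, gives the (2S)-7-geranyloxyflavanone F5.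
  - Soft enolisation (TMSOTf, Et3N, CH2Cl2, 0 °C) gives the trimethylsilyl enol ether F6.
  - Under the conditions of step 7, F6 passes by oxygen transfer and silyl shift to the 3-O-trimethylsilyl ketone F7. The citric acid work-up converts F7 into 16.

*Step 4.*
- What may go wrong:
  - The acyl-palladium may be captured by diethylamine or by a free phenol instead of the alkyne.
  - Alkynylation may run ahead of CO insertion on the electron-rich, partly deprotonated iodide.
  - Silyl groups may transfer from the catechol to resorcinol phenoxides in warm amine.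
- Fallback (from 5 back to 8, and so to 10): C4 comes from a carboxyl carbon, so no acyl-palladium has to choose between nucleophiles.
  - Commercial 2,4-dihydroxybenzoic acid is acetylated (Ac2O, pyridine) to 2,4-diacetoxybenzoic acid F8.
  - F8 is converted with (COCl)2 and catalytic DMF into 2,4-diacetoxybenzoyl chloride F9.
  - An acyl Sonogashira reaction of F9 with 5 (PdCl2(PPh3)2, CuI, Et3N, THF, rt) gives the ynone diacetate F10.
  - Et2NH at rt to 40 °C removes both acetates by aminolysis and gives 8, which closes through 9 to 10 as in the main route.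

*Step 7.*
- What may go wrong:
  - Oxygen transfer from the mild oxaziridine to a hindered trisubstituted enol silane next to the C2 aryl group may be sluggish.
  - The labile diphenylsilyl enol ether may hydrolyse before it is oxidised.
  - Facial selectivity may be incomplete.
- Fallback (from 10 back to 16): the geranyl group is attached after the hydroxylation, so a strong electrophilic oxidant can be used.
  - The conditions of step 6 with Ph2SiH2 (3 equiv) applied to 10 silylate the 7-phenol dehydrogenatively and reduce the pyranone. The product is (2S)-4,7-bis(diphenylsilyloxy)-2-[3,4-bis(tert-butyldimethylsilyloxy)phenyl]-2H-chromene F11.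
  - Classical Rubottom oxidation (mCPBA, NaHCO3, CH2Cl2, −20 °C) anti to the aryl group gives the (2R,3R)-3,7-bis(diphenylsilyloxy) ketone F12.
  - Citric acid work-up gives (2R,3R)-3,7-dihydroxy-3',4'-bis(tert-butyldimethylsilyloxy)flavanone F13.
  - A Mitsunobu reaction with geraniol (PPh3, DIAD, THF, 0 °C) uses the acidic 7-phenol as the pronucleophile and the primary allylic alcohol as the activated partner. The hindered 3-OH is left alone, and the product is 16.

**Further compounds**
F1 | step 6 | 7-benzyloxy-3',4'-bis(tert-butyldimethylsilyloxy)flavone | C(c1ccccc1)Oc1ccc2c(c1)oc(-c1ccc(O[Si](C)(C)C(C)(C)C)c(O[Si](C)(C)C(C)(C)C)c1)cc2=O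
F2 | step 6 | (2S,4S)-7-benzyloxy-3',4'-bis(tert-butyldimethylsilyloxy)flavan-4-ol | C(c1ccccc1)Oc1ccc2c(c1)O[C@H](c1ccc(O[Si](C)(C)C(C)(C)C)c(O[Si](C)(C)C(C)(C)C)c1)C[C@@H]2O
F3 | step 6 | (2S)-7-benzyloxy-3',4'-bis(tert-butyldimethylsilyloxy)flavanone | C(c1ccccc1)Oc1ccc2c(c1)O[C@H](c1ccc(O[Si](C)(C)C(C)(C)C)c(O[Si](C)(C)C(C)(C)C)c1)CC2=O
F4 | step 6 | (2S)-7-hydroxy-3',4'-bis(tert-butyldimethylsilyloxy)flavanone | Oc1ccc2c(c1)O[C@H](c1ccc(O[Si](C)(C)C(C)(C)C)c(O[Si](C)(C)C(C)(C)C)c1)CC2=O
F5 | step 6 | (2S)-7-geranyloxy-3',4'-bis(tert-butyldimethylsilyloxy)flavanone | CC(C)=CCC/C(C)=C/COc1ccc2c(c1)O[C@H](c1ccc(O[Si](C)(C)C(C)(C)C)c(O[Si](C)(C)C(C)(C)C)c1)CC2=O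
F6 | step 6 | (2S)-2-[3,4-bis(tert-butyldimethylsilyloxy)phenyl]-7-geranyloxy-4-(trimethylsilyloxy)-2H-chromene | CC(C)=CCC/C(C)=C/COc1ccc2c(c1)O[C@H](c1ccc(O[Si](C)(C)C(C)(C)C)c(O[Si](C)(C)C(C)(C)C)c1)C=C2O[Si](C)(C)C
F7 | step 6 | (2R,3R)-7-geranyloxy-3-(trimethylsilyloxy)-3',4'-bis(tert-butyldimethylsilyloxy)flavanone | CC(C)=CCC/C(C)=C/COc1ccc2c(c1)O[C@H](c1ccc(O[Si](C)(C)C(C)(C)C)c(O[Si](C)(C)C(C)(C)C)c1)[C@@H](O[Si](C)(C)C)C2=O
F8 | step 4 | 2,4-diacetoxybenzoic acid | CC(=O)Oc1ccc(C(=O)O)c(OC(C)=O)c1
F9 | step 4 | 2,4-diacetoxybenzoyl chloride | CC(=O)Oc1ccc(C(=O)Cl)c(OC(C)=O)c1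
F10 | step 4 | 1-(2,4-diacetoxyphenyl)-3-[3,4-bis(tert-butyldimethylsilyloxy)phenyl]prop-2-yn-1-one | CC(=O)Oc1ccc(C(=O)C#Cc2ccc(O[Si](C)(C)C(C)(C)C)c(O[Si](C)(C)C(C)(C)C)c2)c(OC(C)=O)c1
F11 | step 7 | (2S)-4,7-bis(diphenylsilyloxy)-2-[3,4-bis(tert-butyldimethylsilyloxy)phenyl]-2H-chromene | c1ccc(cc1)[SiH](c1ccccc1)Oc1ccc2c(c1)O[C@H](c1ccc(O[Si](C)(C)C(C)(C)C)c(O[Si](C)(C)C(C)(C)C)c1)C=C2O[SiH](c1ccccc1)c1ccccc1
F12 | step 7 | (2R,3R)-3,7-bis(diphenylsilyloxy)-3',4'-bis(tert-butyldimethylsilyloxy)flavanone | c1ccc(cc1)[SiH](c1ccccc1)Oc1ccc2c(c1)O[C@H](c1ccc(O[Si](C)(C)C(C)(C)C)c(O[Si](C)(C)C(C)(C)C)c1)[C@@H](O[SiH](c1ccccc1)c1ccccc1)C2=O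
F13 | step 7 | (2R,3R)-3,7-dihydroxy-3',4'-bis(tert-butyldimethylsilyloxy)flavanone | Oc1ccc2c(c1)O[C@H](c1ccc(O[Si](C)(C)C(C)(C)C)c(O[Si](C)(C)C(C)(C)C)c1)[C@@H](O)C2=O
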